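**Plan**
1. Retrosynthetic cuts, in order: the enone Cα=Cβ bond (aldol condensation); the C8–acyl bond (aryl anion plus acetyl donor); then, with a carbonyl written back at C4, the C3–C4 bond of the dihydropyran ring; last, the O1–C2 ether bond.
2. Feature behind the key cut: carbinol carbon C3 of the dihydropyran ring is bonded directly to benzylic C4, which sits on C4a of aromatic ring A. Drawn as two formyl carbons, both are acceptors, and C4, being an aryl formyl carbon, is the one a carbene can invert into an acyl anion.
3. Forward order: ring A is bought as a phloroglucinol carbaldehyde whose formyl carbon becomes C4. O1–C2 is made by O-alkylation, the dihydropyran ring closes at C3–C4, the C4 oxygen is removed, and the cinnamoyl arm with ring B is built on C8.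
4. Stereochemistry: C3 is the only stereocentre and is set in the ring closure by a chiral triazolium catalyst. The ketol is (3S) and the target (3R) with no change in space, because C4 outranks C2 as C=O but not as CH2. The E-alkene follows from the condensation.
5. Protecting groups: one MOM ether on O5 runs from step 2 to the last step. It tolerates base, hydride and organolithium and leaves without touching the enone, which a benzyl ether (hydrogenolysis) or an aryl silyl ether (KOH) would not allow.

Key step: step 6

Assumption: triazolium salt T is cis-2-(pentafluorophenyl)-5a,10b-dihydro-4H,6H-indeno[2,1-b][1,2,4]triazolo[4,3-d][1,4]oxazin-2-ium tetrafluoroborate; its two enantiomers are equally available, and the route is written for the one that gives the (3S) ketol.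

Step 1
Reactants: 1 2,4,6-trihydroxybenzaldehyde
Product: 2 2,6-dihydroxy-4-methoxybenzaldehyde
Conditions: Me2SO4 (1.0 equiv), K2CO3 (1.0 equiv), acetone, 23 to 56 °C
Reagents that add atoms: dimethyl sulfate, COS(=O)(=O)OC
Why: Williamson O-methylation with one equivalent of base and electrophile should go to the 4-OH, which is the most acidic hydroxyl and the only one that cannot hydrogen-bond to the formyl oxygen.

Step 2
Reactants: 2 2,6-dihydroxy-4-methoxybenzaldehyde
Product: 3 2-hydroxy-4-methoxy-6-(methoxymethoxy)benzaldehyde
Conditions: MOMCl (1.05 equiv), i-Pr2NEt (1.2 equiv), CH2Cl2, 0 °C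
Reagents that add atoms: chloromethyl methyl ether, COCCl
Why: In this Williamson-type MOM ether formation, once one of the two equivalent ortho hydroxyls has reacted the other is held in a chelate with the formyl oxygen and reacts much more slowly, which favours the mono-ether.

Step 3
Reactants: 3 2-hydroxy-4-methoxy-6-(methoxymethoxy)benzaldehyde; 4 ethyl 2-bromo-2-methylpropanoate
Product: 5 ethyl 2-[2-formyl-5-methoxy-3-(methoxymethoxy)phenoxy]-2-methylpropanoate
Conditions: Cs2CO3 (2 equiv), 4 (2 equiv), DMF, 60 °C
Reagents that add atoms: none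
Why: Williamson O-alkylation of a phenoxide with a tertiary α-bromo ester is the standard route to 2-aryloxy-2-methylpropanoates and is known for salicylaldehydes; excess 4 offsets loss by elimination, and the quaternary α-carbon excludes a follow-up aldol closure onto the formyl group.

Step 4
Reactants: 5 ethyl 2-[2-formyl-5-methoxy-3-(methoxymethoxy)phenoxy]-2-methylpropanoate
Product: 6 2-[2-(hydroxymethyl)-5-methoxy-3-(methoxymethoxy)phenoxy]-2-methylpropan-1-ol
Conditions: LiAlH4 (1.5 equiv), THF, 0 °C; H2O, aq NaOH
Reagents that add atoms: none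
Why: LiAlH4 reduction of ester and aldehyde together removes any need to tell the two carbonyl groups apart, the ethers are inert, and the basic work-up spares the acid-labile trialkoxybenzyl alcohol, which is used crude.

Step 5
Reactants: 6 2-[2-(hydroxymethyl)-5-methoxy-3-(methoxymethoxy)phenoxy]-2-methylpropan-1-ol
Product: 7 2-[2-formyl-5-methoxy-3-(methoxymethoxy)phenoxy]-2-methylpropanal
Conditions: Dess–Martin periodinane (2.6 equiv), pyridine (6 equiv), CH2Cl2, 0 to 23 °C
Reagents that add atoms: none
Why: Double Dess–Martin oxidation should stop at the aldehyde for both primary alcohols, with pyridine buffering the acid that could ionise the benzylic alcohol, and it is fast enough to outrun lactol formation between the two ends.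

Step 6
Reactants: 7 2-[2-formyl-5-methoxy-3-(methoxymethoxy)phenoxy]-2-methylpropanal
Product: 8 (3S)-3-hydroxy-7-methoxy-5-(methoxymethoxy)-2,2-dimethylchroman-4-one
Conditions: triazolium salt T (15 mol %, whichever enantiomer leads to 8), i-Pr2NEt (15 mol %), 4 Å MS, degassed PhMe (0.03 M), Ar, 23 °C; AcOH quench
Reagents that add atoms: none
Why: Proposed new method: the triazolylidene freed from T adds to the aryl formyl group of 7, proton transfer gives the Breslow enaminol in which C4 is nucleophilic, this carbon attacks the side-chain formyl carbon C3, and collapse of the adduct releases the carbene and leaves the C4 ketone. The closest known reaction type is the enantioselective intramolecular crossed benzoin of 2-(2-oxoalkoxy)benzaldehydes with the same catalyst family, which gives tertiary 3-hydroxychroman-4-ones; new here are the aldehyde acceptor, the secondary and therefore enolisable ketol, and the 2,6-dioxygenated donor aldehyde. The dihydropyran ring (O1–C2–C3–C4–C4a–C8a) closes in the 6-exo-trig mode. C3 is controlled by the catalyst: the indane wall covers one face of the enaminol and the enol O–H to acceptor C=O hydrogen bond orients the side chain so that C4 reaches the Re face of the aliphatic formyl group, which corresponds to (3S). The step needs donor/acceptor chemoselectivity, which the substrate supplies because the side-chain aldehyde is α-quaternary and so adds the carbene slowly, whereas the aryl group acidifies the carbinol C–H of its carbene adduct, helped by the electron-poor N-C6F5 group and by the known stabilisation of such adducts by an ortho-alkoxy group. Base is held at the catalyst loading and the reaction is stopped with AcOH so that the ketol should neither enolise nor reopen by retro-benzoin before it is reduced.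

Step 7
Reactants: 8 (3S)-3-hydroxy-7-methoxy-5-(methoxymethoxy)-2,2-dimethylchroman-4-one
Product: 9 (3R,4RS)-7-methoxy-5-(methoxymethoxy)-2,2-dimethylchroman-3,4-diol
Conditions: NaBH4 (1.5 equiv), CeCl3·7H2O (1.0 equiv), MeOH, −40 to 0 °C
Reagents that add atoms: none
Why: Luche-type reduction is fast and weakly basic, so the ketone should be consumed before C3 can epimerise; the new C4 carbinol centre is left uncontrolled because step 8 removes it, and C3 becomes (3R) by descriptor only.

Step 8
Reactants: 9 (3R,4RS)-7-methoxy-5-(methoxymethoxy)-2,2-dimethylchroman-3,4-diol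
Product: 10 (3R)-7-methoxy-5-(methoxymethoxy)-2,2-dimethylchroman-3-ol
Conditions: Et3SiH (10 equiv), CF3CO2H (2 equiv), CH2Cl2 (0.02 M), −40 to 0 °C
Reagents that add atoms: none
Why: In this Kursanov–Parnes ionic hydrogenation the C4 hydroxyl lies ortho/para to three oxygen donors and should ionise with little acid at low temperature, conditions an aryl MOM ether should survive, while excess silane at high dilution traps the cation and no bond to C3 is touched.

Step 9
Reactants: 10 (3R)-7-methoxy-5-(methoxymethoxy)-2,2-dimethylchroman-3-ol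
Product: 11 (3R)-8-bromo-7-methoxy-5-(methoxymethoxy)-2,2-dimethylchroman-3-ol
Conditions: NBS (1.0 equiv), CH2Cl2, −78 to −20 °C, dark
Reagents that add atoms: N-bromosuccinimide, O=C1CCC(=O)N1Br
Why: In electrophilic aromatic bromination C6 lies between two freely rotating alkoxy groups that would be forced out of plane, whereas C8 has the tied-back ring oxygen O1 as one neighbour, the same bias that sends NBS to C8 in 5,7-di-O-alkylflavan-3-ols.

Step 10
Reactants: 11 (3R)-8-bromo-7-methoxy-5-(methoxymethoxy)-2,2-dimethylchroman-3-ol
Product: 13 1-[(3R)-3-hydroxy-7-methoxy-5-(methoxymethoxy)-2,2-dimethylchroman-8-yl]ethanone, via 8-lithio lithium 3-alkoxide 12 (not isolated)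
Conditions: n-BuLi (2.2 equiv), THF, −78 °C; MeC(O)N(OMe)Me (2 equiv), −78 to 0 °C; H2O
Reagents that add atoms: N-methoxy-N-methylacetamide, CON(C)C(C)=O; n-butyllithium, [Li]CCCC (lithium of 12 only)
Why: This is bromine–lithium exchange followed by Weinreb ketone synthesis: the first equivalent of n-BuLi removes the C3–OH proton, the second exchanges C8–Br faster than MOM-directed deprotonation at C6 can occur at −78 °C, and the chelated tetrahedral adduct prevents a second addition.

Step 11
Reactants: 14 4-hydroxybenzaldehyde
Product: 15 4-(methoxymethoxy)benzaldehyde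
Conditions: MOMCl (1.2 equiv), i-Pr2NEt (1.5 equiv), CH2Cl2, 0 to 23 °C
Reagents that add atoms: chloromethyl methyl ether, COCCl
Why: Williamson-type MOM protection of the phenol keeps the aldehyde from turning into an unreactive phenoxide under the basic condensation.

Step 12
Reactants: 13 1-[(3R)-3-hydroxy-7-methoxy-5-(methoxymethoxy)-2,2-dimethylchroman-8-yl]ethanone; 15 4-(methoxymethoxy)benzaldehyde
Product: 16 (E)-1-[(3R)-3-hydroxy-7-methoxy-5-(methoxymethoxy)-2,2-dimethylchroman-8-yl]-3-[4-(methoxymethoxy)phenyl]prop-2-en-1-one
Conditions: KOH (10 equiv), MeOH, 23 to 50 °C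
Reagents that add atoms: none
Why: Claisen–Schmidt condensation is well established for 2,6-dialkoxyacetophenones with non-enolisable aryl aldehydes, the E1cB loss of water gives the conjugated E-enone, and MOM ethers, the free C3 alcohol and the remote stereocentre are inert to hydroxide.

Step 13
Reactants: 16 (E)-1-[(3R)-3-hydroxy-7-methoxy-5-(methoxymethoxy)-2,2-dimethylchroman-8-yl]-3-[4-(methoxymethoxy)phenyl]prop-2-en-1-one
Product: 17 (E)-1-[(3R)-3,5-dihydroxy-7-methoxy-2,2-dimethylchroman-8-yl]-3-(4-hydroxyphenyl)prop-2-en-1-one
Conditions: conc. HCl (3 equiv), MeOH, 40 °C, dark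
Reagents that add atoms: none
Why: Acid-catalysed acetal exchange with methanol removes both aryl MOM groups, and because both positions ortho to the ketone carry ethers (OMe and O1) the chalcone cannot close to a flavanone.

**Compound list**
1 | 2,4,6-trihydroxybenzaldehyde | O=Cc1c(O)cc(O)cc1O | starting material
2 | 2,6-dihydroxy-4-methoxybenzaldehyde | COc1cc(O)c(C=O)c(O)c1 | intermediate
3 | 2-hydroxy-4-methoxy-6-(methoxymethoxy)benzaldehyde | COCOc1cc(OC)cc(O)c1C=O | intermediate
4 | ethyl 2-bromo-2-methylpropanoate | CCOC(=O)C(C)(C)Br | starting material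
5 | ethyl 2-[2-formyl-5-methoxy-3-(methoxymethoxy)phenoxy]-2-methylpropanoate | CCOC(=O)C(C)(C)Oc1cc(OC)cc(OCOC)c1C=O | intermediate
6 | 2-[2-(hydroxymethyl)-5-methoxy-3-(methoxymethoxy)phenoxy]-2-methylpropan-1-ol | COCOc1cc(OC)cc(OC(C)(C)CO)c1CO | intermediate
7 | 2-[2-formyl-5-methoxy-3-(methoxymethoxy)phenoxy]-2-methylpropanal | COCOc1cc(OC)cc(OC(C)(C)C=O)c1C=O | intermediate
8 | (3S)-3-hydroxy-7-methoxy-5-(methoxymethoxy)-2,2-dimethylchroman-4-one | COc1cc(OCOC)c2c(c1)OC(C)(C)[C@H](O)C2=O | intermediate
9 | (3R,4RS)-7-methoxy-5-(methoxymethoxy)-2,2-dimethylchroman-3,4-diol (both C4 epimers) | COc1cc(OCOC)c2c(c1)OC(C)(C)[C@H](O)C2O | intermediate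
10 | (3R)-7-methoxy-5-(methoxymethoxy)-2,2-dimethylchroman-3-ol | COc1cc(OCOC)c2c(c1)OC(C)(C)[C@H](O)C2 | intermediate
11 | (3R)-8-bromo-7-methoxy-5-(methoxymethoxy)-2,2-dimethylchroman-3-ol | COc1cc(OCOC)c2c(c1Br)OC(C)(C)[C@H](O)C2 | intermediate
12 | lithium (3R)-8-lithio-7-methoxy-5-(methoxymethoxy)-2,2-dimethylchroman-3-olate | COc1cc(OCOC)c2c(c1[Li])OC(C)(C)[C@H](O[Li])C2 | intermediate
13 | 1-[(3R)-3-hydroxy-7-methoxy-5-(methoxymethoxy)-2,2-dimethylchroman-8-yl]ethanone | COc1cc(OCOC)c2c(c1C(C)=O)OC(C)(C)[C@H](O)C2 | intermediate
14 | 4-hydroxybenzaldehyde | O=Cc1ccc(O)cc1 | starting material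
15 | 4-(methoxymethoxy)benzaldehyde | COCOc1ccc(C=O)cc1 | intermediate
16 | (E)-1-[(3R)-3-hydroxy-7-methoxy-5-(methoxymethoxy)-2,2-dimethylchroman-8-yl]-3-[4-(methoxymethoxy)phenyl]prop-2-en-1-one | COc1cc(OCOC)c2c(c1C(=O)/C=C/c1ccc(OCOC)cc1)OC(C)(C)[C@H](O)C2 | intermediate
17 | (E)-1-[(3R)-3,5-dihydroxy-7-methoxy-2,2-dimethylchroman-8-yl]-3-(4-hydroxyphenyl)prop-2-en-1-one | COc1cc(O)c2c(c1C(=O)/C=C/c1ccc(O)cc1)OC(C)(C)[C@H](O)C2 | target

Total steps: 13. Longest linear sequence: 12 (steps 1–10, 12, 13).

**Steps most likely to fail**

Step 6 (carries the label).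
- What may go wrong:
  - The acyl-anion equivalent may form only slowly at a formyl group flanked by two alkoxy groups on a very electron-rich ring.
  - The carbene may instead engage the side-chain formyl group, after which expulsion of the aryloxide (internal redox) would break the O1–C2 bond.
  - The C3 configuration may erode through enolisation or reversible benzoin addition.
- The fallback uses known chemistry only, sets out from 3 and returns at 10.
- Addition of 2-methylprop-1-enylmagnesium bromide (2.2 equiv, THF, 0 °C) to the formyl group should give 2-(1-hydroxy-3-methylbut-2-enyl)-5-methoxy-3-(methoxymethoxy)phenol F1.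
- Gentle heating in toluene should bring about dehydrative oxa-6π cyclisation to 7-methoxy-5-(methoxymethoxy)-2,2-dimethyl-2H-chromene F2.
- Jacobsen–Katsuki epoxidation follows, with (R,R)-N,N'-bis(3,5-di-tert-butylsalicylidene)-1,2-cyclohexanediaminomanganese chloride, mCPBA and N-methylmorpholine N-oxide in CH2Cl2 at −78 °C. 2,2-Dimethylchromenes are the model substrate class for this reaction, and it should give (3R,4R)-3,4-epoxy-7-methoxy-5-(methoxymethoxy)-2,2-dimethylchroman F3.
- The crude epoxide is opened at once by LiAlH4 (THF, 0 °C) at benzylic C4 with the C3–O bond intact, which gives 10.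

Step 9.
- What may go wrong: bromination may also occur at C6, or twice, if the steric bias between the two open positions of ring A is too small.
- The fallback replaces electrophilic substitution by directed deprotonation, sets out from 10 and returns at 13, bypassing step 10 as well.
- HCl in MeOH removes the MOM group to give (3R)-7-methoxy-2,2-dimethylchroman-3,5-diol F4.
- TIPSCl and imidazole in DMF silylate only the phenol to give (3R)-7-methoxy-2,2-dimethyl-5-(triisopropylsilyloxy)chroman-3-ol F5.
- n-BuLi (3 equiv) and TMEDA in Et2O at 0 °C deprotonate the alcohol and then C8. C8 is the only position between two coordinating ether oxygens, since the bulky silyl ether neither binds lithium nor leaves room at C6. The product is lithium (3R)-8-lithio-7-methoxy-2,2-dimethyl-5-(triisopropylsilyloxy)chroman-3-olate F6.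
- N-Methoxy-N-methylacetamide converts it into 1-[(3R)-3-hydroxy-7-methoxy-2,2-dimethyl-5-(triisopropylsilyloxy)chroman-8-yl]ethanone F7.
- n-Bu4NF in THF gives 1-[(3R)-3,5-dihydroxy-7-methoxy-2,2-dimethylchroman-8-yl]ethanone F8.
- MOMCl with i-Pr2NEt, selective for the acidic phenol, gives 13.

Step 8.
- What may go wrong:
  - The C4 cation may be captured by ring A of a second molecule (oligomerisation).
  - Acid may remove the neighbouring MOM group or cyclise it onto the C4 oxygen.
  - A 1,2-hydride shift from C3 would erase the stereocentre.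
- The fallback avoids acid and a free cation, sets out from 9 and returns at 10.
- Ac2O, pyridine and DMAP give (3R,4RS)-7-methoxy-5-(methoxymethoxy)-2,2-dimethylchroman-3,4-diyl diacetate F9.
- Hydrogenolysis (H2, Pd/C, EtOAc) cleaves only the benzylic C4–OAc bond to give (3R)-7-methoxy-5-(methoxymethoxy)-2,2-dimethylchroman-3-yl acetate F10.
- K2CO3 in MeOH releases 10.

**Further compounds**
F1 | step 6 | 2-(1-hydroxy-3-methylbut-2-enyl)-5-methoxy-3-(methoxymethoxy)phenol (racemic) | COCOc1cc(OC)cc(O)c1C(O)C=C(C)C
F2 | step 6 | 7-methoxy-5-(methoxymethoxy)-2,2-dimethyl-2H-chromene | COc1cc(OCOC)c2C=CC(C)(C)Oc2c1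
F3 | step 6 | (3R,4R)-3,4-epoxy-7-methoxy-5-(methoxymethoxy)-2,2-dimethylchroman | COc1cc(OCOC)c2c(c1)OC(C)(C)[C@@H]3O[C@H]23
F4 | step 9 | (3R)-7-methoxy-2,2-dimethylchroman-3,5-diol | COc1cc(O)c2c(c1)OC(C)(C)[C@H](O)C2
F5 | step 9 | (3R)-7-methoxy-2,2-dimethyl-5-(triisopropylsilyloxy)chroman-3-ol | COc1cc(O[Si](C(C)C)(C(C)C)C(C)C)c2c(c1)OC(C)(C)[C@H](O)C2
F6 | step 9 | lithium (3R)-8-lithio-7-methoxy-2,2-dimethyl-5-(triisopropylsilyloxy)chroman-3-olate | COc1cc(O[Si](C(C)C)(C(C)C)C(C)C)c2c(c1[Li])OC(C)(C)[C@H](O[Li])C2
F7 | step 9 | 1-[(3R)-3-hydroxy-7-methoxy-2,2-dimethyl-5-(triisopropylsilyloxy)chroman-8-yl]ethanone | COc1cc(O[Si](C(C)C)(C(C)C)C(C)C)c2c(c1C(C)=O)OC(C)(C)[C@H](O)C2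
F8 | step 9 | 1-[(3R)-3,5-dihydroxy-7-methoxy-2,2-dimethylchroman-8-yl]ethanone | COc1cc(O)c2c(c1C(C)=O)OC(C)(C)[C@H](O)C2
F9 | step 8 | (3R,4RS)-7-methoxy-5-(methoxymethoxy)-2,2-dimethylchroman-3,4-diyl diacetate | COc1cc(OCOC)c2c(c1)OC(C)(C)[C@H](OC(C)=O)C2OC(C)=O
F10 | step 8 | (3R)-7-methoxy-5-(methoxymethoxy)-2,2-dimethylchroman-3-yl acetate | COc1cc(OCOC)c2c(c1)OC(C)(C)[C@H](OC(C)=O)C2
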